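## Retrosynthetic overview

1. The C8–OOH group is made last, by a singlet-oxygen ene reaction on the 7,8-alkene of lactone 17 (C–O bond).
2. The δ-lactone and the 14-membered carbocycle arise together by a transannular radical addition (C2 to C1) inside the 16-membered macrolactone 15; that macrocycle is closed through the C3–O–C16 ester bond, not through a C–C bond.
3. Seco acid 13 comes from epoxy alcohol 10 by Payne rearrangement and selenolate opening, which inverts C3 and puts the radical precursor on C2.
4. The C20 chain is farnesol (C2–C13) plus a two-carbon Wittig unit and a three-carbon Horner–Wadsworth–Emmons unit; C3/C4 come from a Sharpless epoxidation and C11/C12 from an amine-catalysed epoxidation of the enal obtained by allylic oxidation.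
5. Ring order: 3,4-epoxide, then 11,12-epoxide, then 16-membered lactone, then δ-lactone and 14-membered carbocycle in one step.

Assumption: atom labels C1–C20 are the cembrane numbers of the target (C1 ring CH carrying C15; C3 lactone O–CH; C4 C(CH3)OH; C8 carries OOH; C11/C12 epoxide; C16 lactone C=O). Commercial (2E,6E)-farnesol is taken as a single isomer.

## Route

Step 1
Reactants: 1 (2E,6E)-farnesol
Product: 2 (2S,3S,6E)-2,3-epoxy-3,7,11-trimethyldodeca-6,10-dien-1-ol
Conditions: Ti(OiPr)4 (5 mol%), L-(+)-diethyl tartrate (6 mol%), tBuOOH (2 equiv), 4 Å MS, CH2Cl2, −20 °C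
Reagents that add atoms: tert-butyl hydroperoxide, CC(C)(C)OO
Why: Sharpless asymmetric epoxidation; the allylic hydroxyl binds the titanium tartrate peroxide complex, so only the 2,3-alkene reacts and L-(+)-tartrate gives the (2S,3S)-epoxide, which fixes C4 for good and C3 in the configuration that step 7 inverts.

Step 2
Reactants: 2 (2S,3S)-2,3-epoxyfarnesol
Product: 4 (2E,6E,10S,11S)-10,11-epoxy-12-hydroxy-2,6,10-trimethyldodeca-2,6-dienal, via allylic alcohol 3 (not isolated)
Conditions: SeO2 (0.3 equiv), tBuOOH (3 equiv), salicylic acid (10 mol%), CH2Cl2, 25 °C; filter; then MnO2 (15 equiv), CH2Cl2, 25 °C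
Reagents that add atoms: tert-butyl hydroperoxide, CC(C)(C)OO (oxygen relayed by catalytic SeO2)
Why: SeO2 allylic oxidation (ene reaction then [2,3]-sigmatropic shift) hydroxylates the (E)-methyl of the terminal trisubstituted alkene, and MnO2 then oxidises only this allylic alcohol because the epoxy alcohol hydroxyl is no longer allylic.

Step 3
Reactants: 4 epoxy enal
Product: 5 (2R,3S,6E,10S,11S)-2,3:10,11-diepoxy-12-hydroxy-2,6,10-trimethyldodec-6-enal
Conditions: 9-amino(9-deoxy)epiquinine (10 mol%), (R)-TRIP phosphoric acid (10 mol%), 50% aq. H2O2 (3 equiv), THF, 40 °C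
Reagents that add atoms: hydrogen peroxide, OO
Why: Amine-catalysed Weitz–Scheffer epoxidation (iminium then enamine); only the enal C=C is electrophilic, so H2O2 adds at that site alone, and the chiral amine/phosphate pair sets C11 and C12 as the trans (2R,3S)-epoxy aldehyde (the quinidine-derived amine with (S)-TRIP is the mirror-image pair if the facial sense has to be reversed).

Step 4
Reactants: 5 bis-epoxy aldehyde; 6 (triphenylphosphoranylidene)acetaldehyde
Product: 7 (2E,4S,5S,8E,12S,13S)-4,5:12,13-diepoxy-14-hydroxy-4,8,12-trimethyltetradeca-2,8-dienal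
Conditions: toluene, 70 °C
Reagents that add atoms: none
Why: Wittig olefination with a stabilised ylide gives the (E)-enal and adds C14 and C1; the α-quaternary epoxy aldehyde cannot epimerise.

Step 5
Reactants: 7 bis-epoxy enal; 8 triethyl 2-phosphonopropionate
Product: 9 ethyl (2E,4E,6S,7S,10E,14S,15S)-6,7:14,15-diepoxy-16-hydroxy-2,6,10,14-tetramethylhexadeca-2,4,10-trienoate
Conditions: LiCl, DBU, MeCN, 25 °C
Reagents that add atoms: none
Why: Horner–Wadsworth–Emmons olefination under Masamune–Roush conditions gives the (E)-trisubstituted enoate (C15, C16, C17) with a base too weak to disturb the epoxy alcohol.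

Step 6
Reactants: 9 dienoate
Product: 10 ethyl (2E,6S,7S,10E,14S,15S)-6,7:14,15-diepoxy-16-hydroxy-2,6,10,14-tetramethylhexadeca-2,10-dienoate
Conditions: 2-nitrobenzenesulfonohydrazide (4 equiv), Et3N, CH2Cl2, 25 °C
Reagents that add atoms: none
Why: Diimide reduction (concerted syn hydrogen transfer) takes the 1,2-disubstituted C13=C14 bond much faster than the two trisubstituted alkenes and does not touch epoxides.

Step 7
Reactants: 10 epoxy alcohol ester
Product: 13 (2E,6S,7S,10E,14S,15S)-6,7-epoxy-14,15-dihydroxy-2,6,10,14-tetramethyl-16-(phenylselanyl)hexadeca-2,10-dienoic acid, via sodium carboxylate 11 (not isolated), via Payne epoxide 12 (not isolated)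
Conditions: 0.5 M aq. NaOH (4 equiv), tBuOH, 40 °C; then PhSeH (1.15 equiv, slow addition), 25 °C, Ar; then 1 M HCl to pH 4
Reagents that add atoms: benzeneselenol, [SeH]c1ccccc1; sodium hydroxide, [Na+].[OH-]
Why: Saponification, then Payne rearrangement (the C2 alkoxide opens the 3,4-epoxide at C3 with inversion, which sets the final C3) and SN2 opening of the terminal epoxide at C2 by selenolate, the selenium variant of the Payne rearrangement–thiolate opening; the distal trisubstituted epoxide has no neighbouring alkoxide and is far slower at 25 °C.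

Step 8
Reactants: 13 seleno diol acid
Product: 15 (3E,7S,8S,11E,15S,16S)-7,8-epoxy-15-hydroxy-3,7,11,15-tetramethyl-16-[(phenylselanyl)methyl]oxacyclohexadeca-3,11-dien-2-one, via mixed anhydride 14 (not isolated)
Conditions: 2-methyl-6-nitrobenzoic anhydride (1.3 equiv), DMAP (3 equiv), CH2Cl2, 25 °C, syringe-pump addition of 13 (final 1 mM)
Reagents that add atoms: none
Why: Shiina macrolactonisation; the mixed anhydride acylates the secondary C3–OH (the tertiary C4–OH is inert) at high dilution and closes the 16-membered ring through the C3–O–C16 bond without touching a stereocentre.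

Step 9
Reactants: 15 macrolactone
Product: 17 (1R,3R,4S,7E,11S,12S,15S)-11,12-epoxy-4-hydroxycembr-7-en-16,3-olide, via C15-epimeric lactone 16 (not isolated)
Conditions: Bu3SnH (1.3 equiv) and AIBN (0.2 equiv) added over 8 h, PhH, 80 °C, 2 mM; then DBU (0.3 equiv), CH2Cl2, 25 °C
Reagents that add atoms: none
Why: Proposed new method: tin-radical abstraction of the phenylselanyl group gives the primary C2 radical (a β-acyloxyalkyl radical), which the 16-membered lactone holds next to the enoate so that it adds 6-endo-trig to the β-carbon C1 (attack at the α-carbon C15 is blocked by its methyl group and would give an unstabilised radical); this one C–C bond contracts the macrolactone into the δ-lactone-bridged 14-membered carbocycle, C1 should form cis to C3 because a chair-like transition state keeps both ring-chain substituents pseudo-equatorial, and the tertiary α-lactone radical is reduced to 16, which DBU equilibrates to the equatorial (trans) C15 methyl of 17; the closest known reaction types are ester-tethered 6-endo Giese cyclisations onto α-substituted acrylates and transannular radical cyclisations of macrocycles.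

Step 10
Reactants: 17 lactone
Product: 18 (1R,3R,4S,6E,8R,11S,12S,15S)-11,12-epoxy-8-hydroperoxy-4-hydroxycembr-6-en-16,3-olide (the target)
Conditions: O2, 5,10,15,20-tetraphenylporphyrin (1 mol%), visible light, CH2Cl2, 0 °C
Reagents that add atoms: dioxygen, O=O
Why: Schenck ene reaction of singlet oxygen with the only alkene; the cis effect limits hydrogen abstraction to the C6/C19 side and hydrogen bonding of the perepoxide to the C4 hydroxyl should steer it to C6–H, so oxygen ends on C8 and the alkene shifts to (E)-C6=C7, with C8 (R) expected from suprafacial attack on the exposed alkene face that the C4 hydroxyl can reach.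

## Compound list

1 | (2E,6E)-farnesol | OC/C=C(\C)CC/C=C(\C)CCC=C(C)C | starting material
2 | (2S,3S,6E)-2,3-epoxy-3,7,11-trimethyldodeca-6,10-dien-1-ol | OC[C@@H]1O[C@@]1(C)CC/C=C(\C)CCC=C(C)C | intermediate
3 | (2S,3S,6E,10E)-2,3-epoxy-3,7,11-trimethyldodeca-6,10-diene-1,12-diol | OC[C@@H]1O[C@@]1(C)CC/C=C(\C)CC/C=C(\C)CO | intermediate (not isolated)
4 | (2E,6E,10S,11S)-10,11-epoxy-12-hydroxy-2,6,10-trimethyldodeca-2,6-dienal | OC[C@@H]1O[C@@]1(C)CC/C=C(\C)CC/C=C(\C)C=O | intermediate
5 | (2R,3S,6E,10S,11S)-2,3:10,11-diepoxy-12-hydroxy-2,6,10-trimethyldodec-6-enal | OC[C@@H]1O[C@@]1(C)CC/C=C(\C)CC[C@@H]1O[C@@]1(C)C=O | intermediate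
6 | (triphenylphosphoranylidene)acetaldehyde | O=CC=P(c1ccccc1)(c1ccccc1)c1ccccc1 | starting material
7 | (2E,4S,5S,8E,12S,13S)-4,5:12,13-diepoxy-14-hydroxy-4,8,12-trimethyltetradeca-2,8-dienal | OC[C@@H]1O[C@@]1(C)CC/C=C(\C)CC[C@@H]1O[C@@]1(C)/C=C/C=O | intermediate
8 | triethyl 2-phosphonopropionate | CCOC(=O)C(C)P(=O)(OCC)OCC | starting material
9 | ethyl (2E,4E,6S,7S,10E,14S,15S)-6,7:14,15-diepoxy-16-hydroxy-2,6,10,14-tetramethylhexadeca-2,4,10-trienoate | OC[C@@H]1O[C@@]1(C)CC/C=C(\C)CC[C@@H]1O[C@@]1(C)/C=C/C=C(\C)C(=O)OCC | intermediate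
10 | ethyl (2E,6S,7S,10E,14S,15S)-6,7:14,15-diepoxy-16-hydroxy-2,6,10,14-tetramethylhexadeca-2,10-dienoate | OC[C@@H]1O[C@@]1(C)CC/C=C(\C)CC[C@@H]1O[C@@]1(C)CC/C=C(\C)C(=O)OCC | intermediate
11 | sodium (2E,6S,7S,10E,14S,15S)-6,7:14,15-diepoxy-16-hydroxy-2,6,10,14-tetramethylhexadeca-2,10-dienoate | OC[C@@H]1O[C@@]1(C)CC/C=C(\C)CC[C@@H]1O[C@@]1(C)CC/C=C(\C)C(=O)[O-].[Na+] | intermediate (not isolated)
12 | sodium (2E,6S,7S,10E,14S,15R)-6,7:15,16-diepoxy-14-hydroxy-2,6,10,14-tetramethylhexadeca-2,10-dienoate | C1O[C@H]1[C@@](C)(O)CC/C=C(\C)CC[C@@H]1O[C@@]1(C)CC/C=C(\C)C(=O)[O-].[Na+] | intermediate (not isolated)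
13 | (2E,6S,7S,10E,14S,15S)-6,7-epoxy-14,15-dihydroxy-2,6,10,14-tetramethyl-16-(phenylselanyl)hexadeca-2,10-dienoic acid | c1ccccc1[Se]C[C@@H](O)[C@@](C)(O)CC/C=C(\C)CC[C@@H]1O[C@@]1(C)CC/C=C(\C)C(=O)O | intermediate
14 | mixed anhydride of 13 with 2-methyl-6-nitrobenzoic acid | c1ccccc1[Se]C[C@@H](O)[C@@](C)(O)CC/C=C(\C)CC[C@@H]1O[C@@]1(C)CC/C=C(\C)C(=O)OC(=O)c1c(C)cccc1[N+](=O)[O-] | intermediate (not isolated)
15 | (3E,7S,8S,11E,15S,16S)-7,8-epoxy-15-hydroxy-3,7,11,15-tetramethyl-16-[(phenylselanyl)methyl]oxacyclohexadeca-3,11-dien-2-one | c1ccccc1[Se]C[C@H]2OC(=O)/C(C)=C/CC[C@]3(C)O[C@H]3CC/C(C)=C/CC[C@]2(C)O | intermediate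
16 | (1R,3R,4S,7E,11S,12S,15R)-11,12-epoxy-4-hydroxycembr-7-en-16,3-olide (C15 epimer of 17) | C[C@H]1C(=O)O[C@@H]2C[C@H]1CC[C@]1(C)O[C@H]1CC/C(C)=C/CC[C@]2(C)O | intermediate (not isolated)
17 | (1R,3R,4S,7E,11S,12S,15S)-11,12-epoxy-4-hydroxycembr-7-en-16,3-olide | C[C@@H]1C(=O)O[C@@H]2C[C@H]1CC[C@]1(C)O[C@H]1CC/C(C)=C/CC[C@]2(C)O | intermediate
18 | (1R,3R,4S,6E,8R,11S,12S,15S)-11,12-epoxy-8-hydroperoxy-4-hydroxycembr-6-en-16,3-olide (CNP0297487.3) | C[C@@H]1C(=O)O[C@@H]2C[C@H]1CC[C@]1(C)O[C@H]1CC[C@@](C)(OO)/C=C/C[C@]2(C)O | target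

## Step count and risks

Total step count: 10. Longest linear sequence: 10 steps (1 to 18).

The three steps most likely to fail are steps 9, 10 and 2.

**Step 9 (the proposed new transformation).** The lactone ester has to reach its s-cis rotamer before the C2 radical can close. Simple reduction, 1,2-acyloxy shift or 6-exo closure onto C7 may win instead. The fallback uses known reactions only; it sets out from 13 and comes back at 17. Esterification of 13 (TMSCHN2, MeOH/toluene, 0 °C) gives methyl (2E,6S,7S,10E,14S,15S)-6,7-epoxy-14,15-dihydroxy-2,6,10,14-tetramethyl-16-(phenylselanyl)hexadeca-2,10-dienoate F1. Radical macrocyclisation of this open-chain selenide (Bu3SnH, AIBN, PhH, 80 °C, 0.5 mM, syringe pump) is a 14-endo Giese addition of the C2 radical to the enoate and needs no ester rotamer. It gives methyl (2RS)-2-[(1R,3R,4S,7E,11S,12S)-11,12-epoxy-3,4-dihydroxy-4,8,12-trimethylcyclotetradec-7-en-1-yl]propanoate F2 together with its C1 epimer. DBU (toluene, 60 °C) then lactonises the C3 hydroxyl onto the ester and equilibrates C15, and chromatography returns 17. This detour closes the carbocycle directly, with lower stereocontrol at C1.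

**Step 10.** Singlet oxygen may abstract a C19 hydrogen instead, giving the C7 hydroperoxide with an exocyclic methylene, or may attack the other alkene face, giving the C8 epimer. The fallback sets out from 17 and comes back at 18. It replaces hydrogen-bond direction by steric direction, which is known to switch the facial and regiochemical preference of the ene reaction for hydroxyl-bearing alkenes. Silylation of 17 (1-(trimethylsilyl)imidazole, CH2Cl2, 25 °C) gives (1R,3R,4S,7E,11S,12S,15S)-11,12-epoxy-4-(trimethylsilyloxy)cembr-7-en-16,3-olide F3. Photo-oxygenation under the step 10 conditions gives (1R,3R,4S,6E,8R,11S,12S,15S)-11,12-epoxy-8-hydroperoxy-4-(trimethylsilyloxy)cembr-6-en-16,3-olide F4. Buffered desilylation (TBAF, AcOH, THF, 0 °C) returns 18.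

**Step 2.** The allylic oxidation has only modest regioselectivity, and the epoxy alcohol is sensitive to the acidic selenium medium. The fallback sets out from 2 and comes back at 4 in one operation. It is a cross-metathesis of the terminal isopropylidene group with methacrolein (5 equiv) using the second-generation Hoveyda–Grubbs catalyst RuCl2(H2IMes)(=CH–C6H4-2-OiPr) (5 mol%) in CH2Cl2 at 40 °C. This gives the (E)-enal directly and makes no compound outside the list (none F0).

Further compounds
F0 | step 2 | none | none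
F1 | step 9 | methyl (2E,6S,7S,10E,14S,15S)-6,7-epoxy-14,15-dihydroxy-2,6,10,14-tetramethyl-16-(phenylselanyl)hexadeca-2,10-dienoate | c1ccccc1[Se]C[C@@H](O)[C@@](C)(O)CC/C=C(\C)CC[C@@H]1O[C@@]1(C)CC/C=C(\C)C(=O)OC
F2 | step 9 | methyl (2RS)-2-[(1R,3R,4S,7E,11S,12S)-11,12-epoxy-3,4-dihydroxy-4,8,12-trimethylcyclotetradec-7-en-1-yl]propanoate | COC(=O)C(C)[C@H]1C[C@@H](O)[C@@](C)(O)CC/C=C(\C)CC[C@@H]2O[C@@]2(C)CC1
F3 | step 10 | (1R,3R,4S,7E,11S,12S,15S)-11,12-epoxy-4-(trimethylsilyloxy)cembr-7-en-16,3-olide | C[C@@H]1C(=O)O[C@@H]2C[C@H]1CC[C@]1(C)O[C@H]1CC/C(C)=C/CC[C@]2(C)O[Si](C)(C)C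
F4 | step 10 | (1R,3R,4S,6E,8R,11S,12S,15S)-11,12-epoxy-8-hydroperoxy-4-(trimethylsilyloxy)cembr-6-en-16,3-olide | C[C@@H]1C(=O)O[C@@H]2C[C@H]1CC[C@]1(C)O[C@H]1CC[C@@](C)(OO)/C=C/C[C@]2(C)O[Si](C)(C)C
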